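**Overview**

- Cuts, in chromanone numbering (O1, C2, C3, C4=O, C4a, C5-C8, C8a). First, the bond from quaternary C8 to the prenyl CH2, which restores the arene. Second, the aryl C8-CH2 bond to the cyclobutylmethyl group. Third, O1-C2 and C4-C4a of the pyranone. Last, the C6 octanoic acid chain is folded onto the C5 oxygen as a 4-pentylcoumarin, which is cut by a Pechmann disconnection to phloroglucinol and a β-keto ester.
- Enabling feature: C8 lies between the C7 ketone and the enol-ether carbon C8a, and C5(OH)=C6 completes a vinylogous acid. The carbocycle is therefore the C8-alkylated keto form of a 5,7-dihydroxy-6,8-dialkylchroman-4-one (an acylphloroglucinol), whose C7 phenoxide is nucleophilic at its ortho carbon C8.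
- The cis-2,2-dimethyl-3-isopropenylcyclobutyl-CH2 group is the four-membered ring (C1, C5, C6, C7) of (1S,5S)-verbenone. Scission of C3=C4 leaves C2 as the future CH2 and C4 as the future isopropenyl carbon.
- Forward order: cyclobutane taken intact from verbenone; coumarin ring (Pechmann); chromanone ring (C-acylation, oxa-Michael closure); iodination and Negishi union of the two halves; conjugate reduction and methanolysis open the lactone to the ester chain; dearomative prenylation; ester hydrolysis.
- Stereochemistry: both cyclobutane centres come from the chiral pool. C2 comes from a quinine-catalysed oxa-Michael addition and C3 from equilibration to trans. The side-chain CH comes from a ligand-controlled CuH reduction, and C8 from the chiral diphosphine on palladium.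

Key step: step 16

Numbering: tricycles 13-20 are numbered as pyrano[2,3-f]chromenes: O1, C2(=O), C3, C4 (pentyl), C4a, C5 (O-substituent), C6, C6a, O7, C8 (OCHMe), C9 (CHMe), C10 (C=O), C10a, C10b. Once the lactone is open, C8/C9/C10 become chromanone C2/C3/C4, O1 becomes the C5 hydroxyl, C4a becomes C6, C5 becomes C7 and C6 becomes C8.

Assumption: the sense of induction of (-)-quinine (step 8) is taken from the behaviour of closely related 7-hydroxy-8-tigloylcoumarins. That of (R)-DTBM-SEGPHOS (step 13) and of the (R,R)-Trost ligand (step 16) is assigned by analogy only. Should a ligand deliver the wrong epimer, its commercial antipode is used under the same conditions.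

**Route**

Step 1
Reactants: 1 (1S,5S)-(-)-verbenone
Product: 3 (1S,3R)-3-acetyl-2,2-dimethylcyclobutane-1-carboxylic acid (cis-pinononic acid), via alpha-keto acid 2 (not isolated)
Conditions: RuCl3·xH2O (2 mol %), NaIO4 (4.5 equiv), MeCN/EtOAc/H2O, 0 °C to rt
Reagents that add atoms: sodium periodate, [Na+].[O-]I(=O)(=O)=O; water, O
Why: Catalytic RuO4 oxidative cleavage of the enone C3=C4 bond leaves C4 as the methyl ketone and C3 as the carboxyl of alpha-keto acid 2, which is decarboxylated oxidatively to the acid at C2, while the two bridgehead carbons are untouched, so the cis relation enforced by the bicycle passes into 3.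

Step 2
Reactants: 3 cis-pinononic acid
Product: 4 methyl (1S,3R)-3-acetyl-2,2-dimethylcyclobutane-1-carboxylate
Conditions: TMSCHN2, PhMe/MeOH 4:1, 0 °C
Reagents that add atoms: (trimethylsilyl)diazomethane, C[Si](C)(C)C=[N+]=[N-]
Why: Diazoalkane esterification runs under neutral conditions at 0 °C, so the enolisable ring carbon next to the acetyl group cannot drift to the trans series.

Step 3
Reactants: 4 methyl cis-3-acetyl-2,2-dimethylcyclobutanecarboxylate
Product: 5 methyl (1S,3S)-2,2-dimethyl-3-(prop-1-en-2-yl)cyclobutane-1-carboxylate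
Conditions: Zn, CH2Br2, TiCl4, THF, -40 to 5 °C (reagent pre-formed); then 4, CH2Cl2, 0 °C to rt
Reagents that add atoms: dibromomethane, BrCBr
Why: Lombardo methylenation uses a non-basic Zn/Ti gem-dimetallic methylene reagent that attacks ketones much faster than esters and is suited to epimerisable ketones, so the cis-configured C3 is kept where a phosphorus ylide could enolise it.

Step 4
Reactants: 5 methyl cis-3-isopropenyl-2,2-dimethylcyclobutanecarboxylate
Product: 6 [(1S,3S)-2,2-dimethyl-3-(prop-1-en-2-yl)cyclobutyl]methanol
Conditions: LiAlH4, Et2O, 0 °C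
Reagents that add atoms: none
Why: Standard hydride reduction of an ester to the primary alcohol, to which the 1,1-disubstituted alkene and both ring stereocentres are inert.

Step 5
Reactants: 6 cis-(3-isopropenyl-2,2-dimethylcyclobutyl)methanol
Product: 7 (1S,3S)-1-(iodomethyl)-2,2-dimethyl-3-(prop-1-en-2-yl)cyclobutane
Conditions: I2, PPh3, imidazole, CH2Cl2, 0 °C to rt
Reagents that add atoms: iodine, II
Why: Appel iodination displaces the oxyphosphonium group by SN2 at the primary carbon, which avoids a cyclobutylcarbinyl cation and therefore ring expansion.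

Step 6
Reactants: 8 phloroglucinol; 9 ethyl 3-oxooctanoate
Product: 10 5,7-dihydroxy-4-pentylcoumarin
Conditions: conc. H2SO4, 90 °C
Reagents that add atoms: none
Why: Pechmann condensation (transesterification, ring hydroxyalkylation, dehydration) is very efficient with phloroglucinol, whose symmetry allows only one coumarin.

Step 7
Reactants: 10 5,7-dihydroxy-4-pentylcoumarin; 11 tigloyl chloride, (E)-2-methylbut-2-enoyl chloride
Product: 12 5,7-dihydroxy-8-[(E)-2-methylbut-2-enoyl]-4-pentylcoumarin
Conditions: AlCl3 (4 equiv), PhNO2/1,2-dichloroethane, 70 °C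
Reagents that add atoms: none
Why: Friedel-Crafts C-acylation of 5,7-dihydroxy-4-alkylcoumarins under AlCl3 is known to favour C8, between the 7-OH and the lactone oxygen, over C6, the minor C6 isomer being removed by chromatography and the heating kept short so that the E-enone does not cyclise prematurely.

Step 8
Reactants: 12 5,7-dihydroxy-4-pentyl-8-tigloylcoumarin
Product: 13 (8R,9S)-5-hydroxy-8,9-dimethyl-4-pentyl-8,9-dihydro-2H,10H-pyrano[2,3-f]chromene-2,10-dione (cis-dimethylchromanone fused to the coumarin)
Conditions: (-)-quinine (20 mol %), PhCl, rt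
Reagents that add atoms: none
Why: In this cinchona-alkaloid-catalysed intramolecular oxa-Michael addition only the 7-OH can reach the enone, quinine holds the phenol at its quinuclidine nitrogen and the carbonyl at its C9 hydroxyl so that oxygen reaches one face of the β-carbon and sets C8 as R, and kinetic protonation of the enol should give mainly the cis isomer, as established for closely related 7-hydroxy-8-tigloylcoumarins.

Step 9
Reactants: 13 cis-(8R,9S)-chromanone
Product: 14 (8R,9R)-5-hydroxy-8,9-dimethyl-4-pentyl-8,9-dihydro-2H,10H-pyrano[2,3-f]chromene-2,10-dione (trans-dimethylchromanone, free 5-OH, free C6-H)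
Conditions: MgI2 (2 equiv), THF, 60 °C
Reagents that add atoms: none
Why: Lewis-acid-mediated epimerisation, in which magnesium bound to the C10 ketone promotes reversible enolisation at C9 only and lets the ring settle in the diequatorial trans isomer, avoids the basic media that would open the ring by retro-oxa-Michael reaction and erode C8.

Step 10
Reactants: 14 trans-(8R,9R)-chromanone
Product: 15 (8R,9R)-5-hydroxy-6-iodo-8,9-dimethyl-4-pentyl-8,9-dihydro-2H,10H-pyrano[2,3-f]chromene-2,10-dione
Conditions: NIS (1.0 equiv), MeCN, 0 °C, dark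
Reagents that add atoms: N-iodosuccinimide, O=C1CCC(=O)N1I
Why: In this electrophilic aromatic iodination C6, ortho to the free 5-OH and to the ring ether oxygen, is the only aromatic CH and far more nucleophilic than the coumarin C3, so one equivalent of NIS in the cold should be selective.

Step 11
Reactants: 15 6-iodo phenol
Product: 16 (8R,9R)-6-iodo-8,9-dimethyl-2,10-dioxo-4-pentyl-8,9-dihydro-2H,10H-pyrano[2,3-f]chromen-5-yl acetate
Conditions: Ac2O, pyridine, DMAP (cat.), CH2Cl2, rt
Reagents that add atoms: acetic anhydride, CC(=O)OC(C)=O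
Why: DMAP-catalysed O-acetylation masks the acidic phenol so that it cannot quench the valuable alkylzinc reagent, makes the aryl iodide less electron-rich for oxidative addition, and needs no deprotection step of its own because it is lost in step 14.

Step 12
Reactants: 7 cis-(3-isopropenyl-2,2-dimethylcyclobutyl)methyl iodide; 16 6-iodo acetate
Product: 18 (8R,9R)-6-{[(1R,3S)-2,2-dimethyl-3-(prop-1-en-2-yl)cyclobutyl]methyl}-8,9-dimethyl-2,10-dioxo-4-pentyl-8,9-dihydro-2H,10H-pyrano[2,3-f]chromen-5-yl acetate, via alkylzinc iodide 17 (not isolated)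
Conditions: 7 (1.5 equiv), Zn dust (BrCH2CH2Br/TMSCl-activated), LiCl, THF, 25-40 °C; then 16, Pd(OAc)2 (4 mol %), SPhos (8 mol %), THF, 25-50 °C
Reagents that add atoms: zinc, [Zn] (kept only in 17)
Why: LiCl-assisted zinc insertion gives a primary alkylzinc iodide that tolerates lactone, ketone and acetate, and Negishi sp3-sp2 coupling with a bulky biarylphosphine favours reductive elimination at the doubly ortho-substituted aryl palladium species over β-hydride elimination, the cyclobutane centres being spectators (the descriptor at the CH2-bearing carbon changes from S to R only through CIP ranking).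

Step 13
Reactants: 18 C6-cyclobutylmethyl coumarin-chromanone acetate
Product: 19 (4S,8R,9R)-6-{[(1R,3S)-2,2-dimethyl-3-(prop-1-en-2-yl)cyclobutyl]methyl}-8,9-dimethyl-2,10-dioxo-4-pentyl-3,4,8,9-tetrahydro-2H,10H-pyrano[2,3-f]chromen-5-yl acetate
Conditions: Cu(OAc)2·H2O (5 mol %), (R)-DTBM-SEGPHOS (5.5 mol %), (EtO)2MeSiH (1.2 equiv), t-BuOH (1.2 equiv), PhMe, 0 °C to rt
Reagents that add atoms: none
Why: Copper hydride-catalysed asymmetric conjugate reduction is known for 4-substituted coumarins and β,β-disubstituted enoates, the ligated CuH delivering hydride to the face of C4 chosen by the ligand to set 4S and tert-butanol protonating the copper enolate, while isolated alkenes and the acetate are inert and the chromanone carbonyl, a doubly ortho-oxygenated and α-branched vinylogous ester, should be the slower acceptor when the silane is limited.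

Step 14
Reactants: 19 (4S)-dihydrocoumarin acetate
Product: 21 methyl (3S)-3-[(2R,3R)-8-{[(1R,3S)-2,2-dimethyl-3-(prop-1-en-2-yl)cyclobutyl]methyl}-5,7-dihydroxy-2,3-dimethyl-4-oxochroman-6-yl]octanoate (both phenols free), via phenol lactone 20 (not isolated)
Conditions: DMAP (0.5 equiv), MeOH, rt to 40 °C; pH 5 buffer wash before concentration
Reagents that add atoms: methanol, CO
Why: In this nucleophile-catalysed transesterification both aryl esters are activated acyl donors, so the acetate is cleaved to 20 and the lactone opened, the open form being held by the excess of methanol and by the new hydrogen bond from the liberated C5-OH to the C4 ketone, while the weakly basic medium leaves the benzylic centre and C3 (already the thermodynamic epimer) alone.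

Step 15
Reactants: 22 prenol (3-methylbut-2-en-1-ol)
Product: 23 tert-butyl 3-methylbut-2-en-1-yl carbonate
Conditions: n-BuLi (1.0 equiv), THF, -78 to 0 °C; Boc2O, 0 °C to rt
Reagents that add atoms: di-tert-butyl dicarbonate, CC(C)(C)OC(=O)OC(=O)OC(C)(C)C
Why: O-acylation of a lithium alkoxide with Boc2O is the standard preparation of allylic tert-butyl carbonates.

Step 16
Reactants: 21 chromanone diphenol methyl ester; 23 tert-butyl prenyl carbonate
Product: 24 methyl (3S)-3-[(2R,3R,8R)-8-{[(1R,3S)-2,2-dimethyl-3-(prop-1-en-2-yl)cyclobutyl]methyl}-5-hydroxy-2,3-dimethyl-8-(3-methylbut-2-en-1-yl)-4,7-dioxo-3,4,7,8-tetrahydro-2H-chromen-6-yl]octanoate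
Conditions: Pd2(dba)3·CHCl3 (2.5 mol %), (R,R)-DACH-phenyl Trost ligand (7.5 mol %), 23 (1.1 equiv), degassed PhMe, 0 °C to rt
Reagents that add atoms: none
Why: Pd(0) ionises 23 with loss of CO2 to a cationic π-prenyl complex and tert-butoxide, which removes the proton of the C7 hydroxyl, the only phenol of 21 not locked in a hydrogen bond to the C4 ketone, and the ambident phenoxide then attacks the CH2 terminus of the allyl ligand through its ortho carbon C8 from outside the metal, leaving the ring as the C7 ketone/C5 enol. The closest known reactions are the Tsuji-Trost dearomative allylation and prenylation of acylphloroglucinols with allylic carbonates and the intermolecular asymmetric allylic dearomatisation of naphthols and substituted phenols with Trost-type diphosphines, and ligand control on a substrate this crowded stretches that precedent. No ring is closed. The one new stereocentre, quaternary C8 (R), is set by the chiral pocket of the ligand, which decides the face of the flat phenoxide that meets the allyl terminus, because C2, C3, the side-chain CH and the cyclobutane centres are too remote to bias it. The step needs C- over O-alkylation (O-prenyl ethers of this acidic phenol re-ionise under Pd(0) whereas the dienone cannot revert), C8 over C6 (C8 carries a CH2 group, C6 a branched CH) and linear over reverse prenyl (a soft nucleophile building a quaternary carbon takes the unsubstituted terminus). Over-alkylation at C6 of the product is held back by the small excess of 23 and the weak nucleophilicity of the vinylogous acid anion, and the near-neutral medium spares C2 and C3.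

Step 17
Reactants: 24 dearomatised methyl ester
Product: 25 (3S)-3-[(2R,3R,8R)-8-{[(1R,3S)-2,2-dimethyl-3-(prop-1-en-2-yl)cyclobutyl]methyl}-5-hydroxy-2,3-dimethyl-8-(3-methylbut-2-en-1-yl)-4,7-dioxo-3,4,7,8-tetrahydro-2H-chromen-6-yl]octanoic acid (CNP0208815.1)
Conditions: LiOH (4 equiv), THF/MeOH/H2O, 0 °C to rt; then 1 M HCl to pH 3-4, 0 °C
Reagents that add atoms: lithium hydroxide, [Li+].[OH-]
Why: In this saponification of an unhindered methyl ester the vinylogous acid is deprotonated first, and its delocalised anion protects the C4 carbonyl from enolisation at C3 and from retro-oxa-Michael opening, so no stereocentre is at risk, and cold, mild acidification spares both alkenes.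

**Compound list**

1 | (1S,5S)-(-)-verbenone | CC1=CC(=O)[C@H]2C[C@@H]1C2(C)C | starting material
2 | 2-[(1S,3R)-3-acetyl-2,2-dimethylcyclobutyl]-2-oxoacetic acid | CC(=O)[C@@H]1C[C@H](C(=O)C(=O)O)C1(C)C | intermediate
3 | (1S,3R)-3-acetyl-2,2-dimethylcyclobutane-1-carboxylic acid | CC(=O)[C@@H]1C[C@H](C(=O)O)C1(C)C | intermediate
4 | methyl (1S,3R)-3-acetyl-2,2-dimethylcyclobutane-1-carboxylate | CC(=O)[C@@H]1C[C@H](C(=O)OC)C1(C)C | intermediate
5 | methyl (1S,3S)-2,2-dimethyl-3-(prop-1-en-2-yl)cyclobutane-1-carboxylate | C=C(C)[C@@H]1C[C@H](C(=O)OC)C1(C)C | intermediate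
6 | [(1S,3S)-2,2-dimethyl-3-(prop-1-en-2-yl)cyclobutyl]methanol | C=C(C)[C@@H]1C[C@H](CO)C1(C)C | intermediate
7 | (1S,3S)-1-(iodomethyl)-2,2-dimethyl-3-(prop-1-en-2-yl)cyclobutane | C=C(C)[C@@H]1C[C@H](CI)C1(C)C | intermediate
8 | phloroglucinol | Oc1cc(O)cc(O)c1 | starting material
9 | ethyl 3-oxooctanoate | CCCCCC(=O)CC(=O)OCC | starting material
10 | 5,7-dihydroxy-4-pentylcoumarin | CCCCCC1=CC(=O)Oc2cc(O)cc(O)c12 | intermediate
11 | tigloyl chloride | C/C=C(\C)C(=O)Cl | starting material
12 | 5,7-dihydroxy-8-[(E)-2-methylbut-2-enoyl]-4-pentylcoumarin | CCCCCC1=CC(=O)Oc2c(C(=O)/C(C)=C/C)c(O)cc(O)c12 | intermediate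
13 | cis-(8R,9S)-5-hydroxy-8,9-dimethyl-4-pentyl-8,9-dihydro-2H,10H-pyrano[2,3-f]chromene-2,10-dione | CCCCCC1=CC(=O)Oc2c1c(O)cc1O[C@H](C)[C@H](C)C(=O)c21 | intermediate
14 | trans-(8R,9R)-5-hydroxy-8,9-dimethyl-4-pentyl-8,9-dihydro-2H,10H-pyrano[2,3-f]chromene-2,10-dione | CCCCCC1=CC(=O)Oc2c1c(O)cc1O[C@H](C)[C@@H](C)C(=O)c21 | intermediate
15 | 6-iodo derivative of 14 | CCCCCC1=CC(=O)Oc2c1c(O)c(I)c1O[C@H](C)[C@@H](C)C(=O)c21 | intermediate
16 | 5-O-acetyl-6-iodo derivative of 14 | CCCCCC1=CC(=O)Oc2c1c(OC(C)=O)c(I)c1O[C@H](C)[C@@H](C)C(=O)c21 | intermediate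
17 | {[(1S,3S)-2,2-dimethyl-3-(prop-1-en-2-yl)cyclobutyl]methyl}zinc iodide | C=C(C)[C@@H]1C[C@H](C[Zn]I)C1(C)C | intermediate
18 | 6-(cyclobutylmethyl) coumarin-chromanone, 5-acetate | C=C(C)[C@@H]1C[C@H](Cc2c(OC(C)=O)c3C(CCCCC)=CC(=O)Oc3c3c2O[C@H](C)[C@@H](C)C3=O)C1(C)C | intermediate
19 | (4S)-4-pentyl dihydrocoumarin-chromanone, 5-acetate | C=C(C)[C@@H]1C[C@H](Cc2c(OC(C)=O)c3c(OC(=O)C[C@@H]3CCCCC)c3c2O[C@H](C)[C@@H](C)C3=O)C1(C)C | intermediate
20 | (4S)-4-pentyl dihydrocoumarin-chromanone, free 5-OH | C=C(C)[C@@H]1C[C@H](Cc2c(O)c3c(OC(=O)C[C@@H]3CCCCC)c3c2O[C@H](C)[C@@H](C)C3=O)C1(C)C | intermediate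
21 | aromatic chromanone methyl ester, 5-OH and 7-OH free | C=C(C)[C@@H]1C[C@H](Cc2c(O)c([C@@H](CCCCC)CC(=O)OC)c(O)c3c2O[C@H](C)[C@@H](C)C3=O)C1(C)C | intermediate
22 | prenol | CC(C)=CCO | starting material
23 | tert-butyl 3-methylbut-2-en-1-yl carbonate | CC(C)=CCOC(=O)OC(C)(C)C | intermediate
24 | (8R)-dearomatised methyl ester | C=C(C)[C@@H]1C[C@H](C[C@@]2(CC=C(C)C)C(=O)C([C@@H](CCCCC)CC(=O)OC)=C(O)C3=C2O[C@H](C)[C@@H](C)C3=O)C1(C)C | intermediate
25 | CNP0208815.1 | C=C(C)[C@@H]1C[C@H](C[C@@]2(CC=C(C)C)C(=O)C([C@@H](CCCCC)CC(=O)O)=C(O)C3=C2O[C@H](C)[C@@H](C)C3=O)C1(C)C | target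

**Totals**

Total step count: 17.
Longest linear sequence: 11 steps, from 8 through steps 6-14, 16 and 17. The verbenone branch gives 10 steps.

**Steps most likely to fail**

Step 16.
- What may go wrong: the ligand pocket may not distinguish the two faces of a flat phenoxide whose reacting carbon is already fully substituted. Turnover may also stall while the O-prenyl ether builds up, or while the C7 phenoxide closes onto the methyl ester.
- Fallback: π-allyl chemistry is given up for classical alkylative dearomatisation.
- Setting out from 21, both phenols are converted into the dilithium salt (LiHMDS, 2 equiv, PhMe/THF, -78 °C) and alkylated with prenyl bromide (1 equiv, -78 to 0 °C).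
- Tight lithium ion pairs in a weakly polar medium favour carbon over oxygen and the less hindered C8.
- Without facial control the reaction would give 24 together with the (8S)-epimer of 24 F1. The five resident stereocentres make these diastereomers, which would be separated by chromatography. The route is rejoined at 24.

Step 13.
- What may go wrong: hydride may go to the chromanone carbonyl, or onward to the aryl lactone carbonyl, instead of only to the crowded C4. Selectivity between the acceptors would then be lost.
- Fallback: the competing ketone is taken out of play first.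
- Setting out from 18, Luche reduction (NaBH4, CeCl3·7H2O, MeOH/THF, -40 °C) gives the all-trans (8R,9S,10S)-10-hydroxy compound F2.
- The same CuH/(R)-DTBM-SEGPHOS/silane system then finds the coumarin as the only conjugate acceptor and gives the (4S)-dihydrocoumarin chromanol F3. Its hydroxyl is silylated transiently by the silane and freed with aqueous NH4F.
- Dess-Martin oxidation of the benzylic alcohol comes back to the route at 19.

Step 12.
- What may go wrong: the cyclobutylcarbinyl radical formed at the zinc surface may fragment towards the tertiary radical.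
- Oxidative addition and transmetalation at the doubly ortho-substituted iodide may also be sluggish, which leads to protodeiodination.
- Fallback: the organometallic partner is changed.
- Setting out from 7, iodine-lithium exchange (t-BuLi, 2.1 equiv, pentane/Et2O, -78 °C) is a polar process at this temperature. It gives the cis-cyclobutylmethyllithium F4.
- F4 is trapped with B-methoxy-9-BBN as the lithium B-alkyl-B-methoxy-9-BBN ate complex F5.
- F5 transfers its primary alkyl group to 16 under PdCl2(dppf) in THF/DMF at rt to 50 °C without added base (B-alkyl Suzuki-Miyaura coupling, 9-MeO-9-BBN variant), so acetate and lactone are safe. The route is rejoined at 18.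

**Further compounds**

F1 | step 16 | (8S)-epimer of 24 | C=C(C)[C@@H]1C[C@H](C[C@]2(CC=C(C)C)C(=O)C([C@@H](CCCCC)CC(=O)OC)=C(O)C3=C2O[C@H](C)[C@@H](C)C3=O)C1(C)C
F2 | step 13 | (8R,9S,10S)-10-hydroxy analogue of 18 (ketone reduced, coumarin intact) | C=C(C)[C@@H]1C[C@H](Cc2c(OC(C)=O)c3C(CCCCC)=CC(=O)Oc3c3c2O[C@H](C)[C@@H](C)[C@@H]3O)C1(C)C
F3 | step 13 | (4S,8R,9S,10S)-10-hydroxy analogue of 19 | C=C(C)[C@@H]1C[C@H](Cc2c(OC(C)=O)c3c(OC(=O)C[C@@H]3CCCCC)c3c2O[C@H](C)[C@@H](C)[C@@H]3O)C1(C)C
F4 | step 12 | cis-(3-isopropenyl-2,2-dimethylcyclobutyl)methyllithium, configuration as in 7 | C=C(C)[C@@H]1C[C@H](C[Li])C1(C)C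
F5 | step 12 | lithium B-[cis-(3-isopropenyl-2,2-dimethylcyclobutyl)methyl]-B-methoxy-9-borabicyclo[3.3.1]nonane ate complex | [Li+].C=C(C)[C@@H]1C[C@H](C[B-]2(OC)C3CCCC2CCC3)C1(C)C
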